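**Plan**

1. Atom labels used throughout: C1 lactone carbonyl, C2, C3 (ring-fusion CH on the peroxide), C4 (ring-fusion carbon with methyl and lactone oxygen), C5, C6 (methyl, hexadecyl, peroxide oxygen), C7 and C8 (first chain carbons).
2. Enabling feature: in the γ-lactone, C3 lies between the oxygenated C4 and the C2–C1 acyl arm, and the O–O bridge of the 1,2-dioxane ties C3 to C6. This is the imprint of a C6 hydroperoxide, carbon monoxide and the C4 hydroxyl adding across a C3=C2 vinyl group.
3. Retrosynthesis: restore a C7 hydroxyl (through the C7=C8 alkene); cut C3–O(peroxide), C2–C1 and C1–O(lactone) together; then C6–OOH (epoxide perhydrolysis), C3=C2 (methylenation), C4–C5 (enolate alkylation) and C6=C7 (Wittig).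
4. Forward: the C16 chain is joined to a lactate-derived dioxolanone through an allylic bromide, the acyclic vinyl carbinol hydroperoxide is built, and both rings then form in one operation, the 1,2-dioxane first and the γ-lactone second.
5. Stereochemistry: C4 from (R)-lactic acid by self-regeneration of stereocentres; C6 from a Shi epoxidation followed by invertive opening with H2O2; C3 in the cascade under control of C4 and C6; the auxiliary C7 carbinol is erased at the end.

Key step: step 11

Remark on the chemistry: the alkene of step 12 is expected as an E/Z mixture (the E isomer is drawn); both isomers give the same product in step 13.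

**Route**

Step 1
Reactants: 1 (R)-lactic acid; 2 pivalaldehyde (2,2-dimethylpropanal)
Product: 3 (2R,5R)-2-tert-butyl-5-methyl-1,3-dioxolan-4-one (cis)
Conditions: TsOH·H2O (cat.), H2SO4 (cat.), pentane, reflux, Dean–Stark; crystallisation from pentane/Et2O at −78 °C
Reagents that add atoms: none
Why: Acid-catalysed acetalisation of the α-hydroxy acid with azeotropic removal of water should favour the cis acetal, which crystallises pure and stores the lactate configuration in the new acetal centre.

Step 2
Reactants: 4 hexadecanal; 5 ethyl 2-(triphenyl-λ5-phosphanylidene)propanoate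
Product: 6 ethyl (2E)-2-methyloctadec-2-enoate
Conditions: toluene, 80 °C
Reagents that add atoms: none
Why: Wittig olefination with a stabilised α-branched ylide should give the trisubstituted enoate with high E selectivity, fixing the C6=C7 geometry.

Step 3
Reactants: 6 ethyl (2E)-2-methyloctadec-2-enoate
Product: 7 (2E)-2-methyloctadec-2-en-1-ol
Conditions: iBu2AlH (2.2 equiv), CH2Cl2, −78 to 0 °C
Reagents that add atoms: none
Why: 1,2-Reduction of the conjugated ester by the aluminium hydride should give the allylic alcohol without touching the alkene.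

Step 4
Reactants: 7 (2E)-2-methyloctadec-2-en-1-ol
Product: 8 (2E)-1-bromo-2-methyloctadec-2-ene
Conditions: CBr4, PPh3, CH2Cl2, 0 °C
Reagents that add atoms: tetrabromomethane, BrC(Br)(Br)Br
Why: Appel bromination converts the primary allylic alcohol into the bromide under neutral conditions, without allylic transposition or loss of alkene geometry.

Step 5
Reactants: 3 (2R,5R)-2-tert-butyl-5-methyl-1,3-dioxolan-4-one; 8 (2E)-1-bromo-2-methyloctadec-2-ene
Product: 10 (2R,5S)-2-tert-butyl-5-methyl-5-[(2E)-2-methyloctadec-2-en-1-yl]-1,3-dioxolan-4-one, via lithium enolate 9 (not isolated)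
Conditions: LiN(iPr)2, THF, −78 °C; then 8, THF/DMPU, −78 to −30 °C
Reagents that add atoms: none
Why: Enolate alkylation with self-regeneration of the stereocentre: the allylic bromide should attack the planar enolate on the face opposite the tert-butyl group, so the C4–C5 bond takes the place of the lactate hydrogen and sets C4.

Step 6
Reactants: 10 (2R,5S)-2-tert-butyl-5-methyl-5-[(2E)-2-methyloctadec-2-en-1-yl]-1,3-dioxolan-4-one
Product: 11 (2S,4E)-2,4-dimethylicos-4-ene-1,2-diol
Conditions: LiAlH4, THF, 0 °C to rt
Reagents that add atoms: none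
Why: Hydride reduction of the lactone carbonyl with release of the acetal carbon as neopentyl alcohol should unmask the primary/tertiary 1,2-diol without affecting the quaternary centre or the alkene.

Step 7
Reactants: 11 (2S,4E)-2,4-dimethylicos-4-ene-1,2-diol
Product: 12 (2S,4E)-2-hydroxy-2,4-dimethylicos-4-enal
Conditions: IBX, DMSO/THF, rt
Reagents that add atoms: none
Why: IBX oxidation takes the primary alcohol of a 1,2-diol to the α-hydroxy aldehyde without glycol cleavage, and the quaternary α-carbon cannot epimerise.

Step 8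
Reactants: 12 (2S,4E)-2-hydroxy-2,4-dimethylicos-4-enal
Product: 13 (3S,5E)-3,5-dimethylhenicosa-1,5-dien-3-ol
Conditions: Ph3PCH3Br, KOtBu (3 equiv each), THF, 0 °C; then 12, 0 °C to rt
Reagents that add atoms: methyltriphenylphosphonium bromide, C[P+](c1ccccc1)(c1ccccc1)c1ccccc1.[Br-]
Why: Wittig methylenation with excess non-stabilised ylide (one equivalent is held by the hydroxyl) should convert the α-hydroxy aldehyde into the vinyl carbinol at low temperature, before α-ketol rearrangement can compete.

Step 9
Reactants: 13 (3S,5E)-3,5-dimethylhenicosa-1,5-dien-3-ol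
Product: 14 (2S)-2-methyl-1-[(2R,3R)-2-methyl-3-pentadecyloxiran-2-yl]but-3-en-2-ol
Conditions: Shi ketone (D-fructose-derived, 30 mol%), KHSO5 (as 2KHSO5·KHSO4·K2SO4), K2CO3, Bu4NHSO4, MeCN/(MeO)2CH2/aq. Na2B4O7 buffer, 0 °C
Reagents that add atoms: potassium peroxymonosulfate KHSO5, [K+].[O-]S(=O)(=O)OO
Why: Shi asymmetric epoxidation: the chiral dioxirane should react with the electron-rich E-trisubstituted alkene far faster than with the vinyl group and, through the spiro transition state, deliver the (2R,3R)-epoxide under catalyst control.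

Step 10
Reactants: 14 (2S)-2-methyl-1-[(2R,3R)-2-methyl-3-pentadecyloxiran-2-yl]but-3-en-2-ol; 15 hydrogen peroxide
Product: 16 (3S,5S,6R)-5-hydroperoxy-3,5-dimethylhenicos-1-ene-3,6-diol
Conditions: H2O2 (anhydrous, ca. 1 M in Et2O, 10 equiv), H3PMo12O40 (3 mol%), Et2O, 0 °C to rt
Reagents that add atoms: none
Why: Acid-catalysed perhydrolysis of a trisubstituted epoxide: H2O2 should attack the more substituted carbon C6 in a borderline SN2 opening with inversion, which sets the peroxide-bearing C6 stereocentre and leaves C7 as the (R)-carbinol.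

Step 11
Reactants: 16 (3S,5S,6R)-5-hydroperoxy-3,5-dimethylhenicos-1-ene-3,6-diol; 17 carbon monoxide
Product: 20 (3S,4aS,7aS)-3-[(1R)-1-hydroxyhexadecyl]-3,4a-dimethyl-tetrahydrofuro[3,2-c][1,2]dioxin-6-one (7-hydroxy bicycle), via alkylpalladium acetate 18 (not isolated), via acylpalladium acetate 19 (not isolated)
Conditions: Pd(OAc)2 (10 mol%), p-benzoquinone (2 equiv), CO (1 atm), THF, 0 °C to rt
Reagents that add atoms: none
Why: Proposed new method: divalent palladium binds the vinyl group and the C6 hydroperoxide adds to the internal carbon C3 (6-exo-trig peroxypalladation, closing the 1,2-dioxane in 18), CO inserts into the primary C2–Pd bond (19), and the tertiary C4 hydroxyl, held on palladium as a chelate, is acylated in a 5-exo-trig lactonisation that releases zerovalent palladium for reoxidation by benzoquinone. The closest known reactions are the cyclisation of unsaturated hydroperoxides to 1,2-dioxanes with Pd(OAc)2/benzoquinone and the oxycarbonylation–lactonisation of alkene diols to cis-fused bicyclic lactones under CO; here a hydroperoxide takes the role of the hydroxyl nucleophile of the latter. C3 is the only new stereocentre and is controlled by C4 and C6: the chair that keeps both methyl groups equatorial places the C4 hydroxyl axial, only the C3 epimer with the CH2Pd arm gauche to that hydroxyl can chelate and lactonise, a trans-fused lactone would force the two methyls 1,3-diaxial, and reversible peroxypalladation should therefore funnel material to the cis-fused product. The step needs the hydroperoxide to outcompete the C7 hydroxyl (also a six-ring closure), which its α-effect nucleophilicity, higher acidity and the crowding of the C7 carbinol next to quaternary C6 should secure, and it needs internal rather than terminal attack, which the exo mode and Markovnikov polarisation secure. It also needs CO capture to outrun β-hydride loss from C3 and O–O cleavage at palladium, hence 1 atm CO, chelation by the C4 hydroxyl, low temperature and benzoquinone instead of a copper reoxidant.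

Step 12
Reactants: 20 (3S,4aS,7aS)-3-[(1R)-1-hydroxyhexadecyl]-3,4a-dimethyl-tetrahydrofuro[3,2-c][1,2]dioxin-6-one
Product: 22 (3S,4aS,7aS)-3-[(1E)-hexadec-1-en-1-yl]-3,4a-dimethyl-tetrahydrofuro[3,2-c][1,2]dioxin-6-one, via C7 sulfamate ester 21 (not isolated)
Conditions: Burgess reagent (MeO2CN−SO2N+Et3), benzene, rt then 50 °C
Reagents that add atoms: none
Why: Burgess dehydration: the sulfamate forms at the only free hydroxyl and should undergo thermal syn elimination through a cyclic transition state; because C6 is quaternary only a C8 hydrogen can be lost, so the C7=C8 alkene must result under neutral conditions that the peroxide and lactone should tolerate.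

Step 13
Reactants: 22 (3S,4aS,7aS)-3-[(1E)-hexadec-1-en-1-yl]-3,4a-dimethyl-tetrahydrofuro[3,2-c][1,2]dioxin-6-one
Product: 23 (3R,4aS,7aS)-3-hexadecyl-3,4a-dimethyl-tetrahydrofuro[3,2-c][1,2]dioxin-6-one (CNP0079571.1)
Conditions: KO2CN=NCO2K (excess), AcOH, MeOH/CH2Cl2, 0 °C to rt
Reagents that add atoms: none
Why: Diimide reduction: diimide generated in the flask transfers H2 to the disubstituted alkene through a concerted cyclic transition state and, unlike catalytic hydrogenation or hydride reagents, should leave the O–O bond and the lactone intact.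

**Compound list**

1 | (R)-lactic acid | C[C@@H](O)C(=O)O | starting material
2 | pivalaldehyde | CC(C)(C)C=O | starting material
3 | (2R,5R)-2-tert-butyl-5-methyl-1,3-dioxolan-4-one | C[C@H]1O[C@@H](C(C)(C)C)OC1=O | intermediate
4 | hexadecanal | CCCCCCCCCCCCCCCC=O | starting material
5 | ethyl 2-(triphenyl-λ5-phosphanylidene)propanoate | CCOC(=O)C(C)=P(c1ccccc1)(c1ccccc1)c1ccccc1 | starting material
6 | ethyl (2E)-2-methyloctadec-2-enoate | CCCCCCCCCCCCCCC/C=C(\C)C(=O)OCC | intermediate
7 | (2E)-2-methyloctadec-2-en-1-ol | CCCCCCCCCCCCCCC/C=C(\C)CO | intermediate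
8 | (2E)-1-bromo-2-methyloctadec-2-ene | CCCCCCCCCCCCCCC/C=C(\C)CBr | intermediate
9 | lithium (2R)-2-tert-butyl-5-methyl-1,3-dioxol-4-olate (enolate of 3) | CC1=C(O[Li])O[C@H](C(C)(C)C)O1 | intermediate
10 | (2R,5S)-2-tert-butyl-5-methyl-5-[(2E)-2-methyloctadec-2-en-1-yl]-1,3-dioxolan-4-one | C[C@@]1(C/C(C)=C/CCCCCCCCCCCCCCC)O[C@@H](C(C)(C)C)OC1=O | intermediate
11 | (2S,4E)-2,4-dimethylicos-4-ene-1,2-diol | C[C@@](CO)(C/C(C)=C/CCCCCCCCCCCCCCC)O | intermediate
12 | (2S,4E)-2-hydroxy-2,4-dimethylicos-4-enal | C[C@@](C=O)(C/C(C)=C/CCCCCCCCCCCCCCC)O | intermediate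
13 | (3S,5E)-3,5-dimethylhenicosa-1,5-dien-3-ol | C[C@@](C=C)(C/C(C)=C/CCCCCCCCCCCCCCC)O | intermediate
14 | (2S)-2-methyl-1-[(2R,3R)-2-methyl-3-pentadecyloxiran-2-yl]but-3-en-2-ol | C=C[C@@](C)(O)C[C@@]1(C)O[C@@H]1CCCCCCCCCCCCCCC | intermediate
15 | hydrogen peroxide | OO | starting material
16 | (3S,5S,6R)-5-hydroperoxy-3,5-dimethylhenicos-1-ene-3,6-diol (cascade precursor) | C=C[C@@](C)(O)C[C@](C)(OO)[C@H](O)CCCCCCCCCCCCCCC | intermediate
17 | carbon monoxide | [C-]#[O+] | starting material
18 | alkylpalladium acetate: 1,2-dioxane closed at C3, AcO–Pd on the C2 methylene, C4 hydroxyl free | CCCCCCCCCCCCCCC[C@@H](O)[C@]1(C)C[C@](C)(O)[C@H](C[Pd]OC(C)=O)OO1 | intermediate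
19 | acylpalladium acetate: as 18 after CO insertion into the C2–Pd bond | CCCCCCCCCCCCCCC[C@@H](O)[C@]1(C)C[C@](C)(O)[C@H](CC(=O)[Pd]OC(C)=O)OO1 | intermediate
20 | (3S,4aS,7aS)-3-[(1R)-1-hydroxyhexadecyl]-3,4a-dimethyl-tetrahydrofuro[3,2-c][1,2]dioxin-6-one (cis-fused; 7-hydroxy derivative of the target) | CCCCCCCCCCCCCCC[C@@H](O)[C@]1(C)C[C@]2(C)OC(=O)C[C@@H]2OO1 | intermediate
21 | C7 O-sulfamate of 20, methyl N-(alkoxysulfonyl)carbamate | CCCCCCCCCCCCCCC[C@@H](OS(=O)(=O)NC(=O)OC)[C@]1(C)C[C@]2(C)OC(=O)C[C@@H]2OO1 | intermediate
22 | (3S,4aS,7aS)-3-[(1E)-hexadec-1-en-1-yl]-3,4a-dimethyl-tetrahydrofuro[3,2-c][1,2]dioxin-6-one | CCCCCCCCCCCCCC/C=C/[C@]1(C)C[C@]2(C)OC(=O)C[C@@H]2OO1 | intermediate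
23 | (3R,4aS,7aS)-3-hexadecyl-3,4a-dimethyl-tetrahydrofuro[3,2-c][1,2]dioxin-6-one (CNP0079571.1) | CCCCCCCCCCCCCCCC[C@]1(C)C[C@]2(C)OC(=O)C[C@@H]2OO1 | target

**Step count and risks**

Total step count: 13. Longest linear sequence: 12 steps (hexadecanal 4 to target 23, steps 2 to 13).

Steps most likely to fail:

1. Step 11. The β-peroxyalkylpalladium species may collapse by hydride shift with O–O cleavage (Wacker-type ketone formation). The hydroperoxide may also be reduced by CO or by reduced palladium, or the C7 hydroxyl may attack the alkene in its place. The fallback uses known chemistry, sets out from aldehyde 12 and returns at 20. Condensation of 12 with ketenylidenetriphenylphosphorane (Ph3P=C=C=O, toluene, reflux; O-acylation then intramolecular Wittig) should give the butenolide (5S)-5-methyl-5-[(2E)-2-methyloctadec-2-en-1-yl]furan-2(5H)-one F1. Shi epoxidation under the conditions of step 9 (the electron-poor ring alkene is inert) should give the epoxy butenolide F2. Perhydrolysis as in step 10 should give the hydroperoxy butenolide F3. Catalytic Et2NH in CF3CH2OH at rt should then bring about intramolecular peroxy-Michael addition of the C6 hydroperoxide to C3 (6-exo-trig, cis-fused by the geometry of the tether) and give 20.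

2. Step 10. The tertiary allylic C4 carbinol may ionise under the acid catalyst, the C4 hydroxyl may capture the activated epoxide, or the epoxide may rearrange by hydride shift before H2O2 arrives. The fallback sets out from dienol 13 and returns at 16. Silylation (Et3SiOTf, 2,6-lutidine, CH2Cl2, −78 °C) should give the triethylsilyl ether F4. Shi epoxidation then gives the silyl-protected epoxide F5, perhydrolysis gives the silyl-protected hydroperoxy alcohol F6, and HF·pyridine in THF removes the silyl group to give 16.

3. Step 12. The C7 sulfamate may ionise next to the peroxide-bearing quaternary C6, leading to 1,2-shift or Criegee-type O–O heterolysis instead of syn elimination; the liberated amine may also induce β-elimination of the peroxide from the lactone. The fallback sets out from 20 and returns at 23, never places a leaving group on C7 and bypasses steps 12 and 13. Dess–Martin oxidation (NaHCO3-buffered CH2Cl2) should give the C7 ketone F7. Condensation with TsNHNH2 (EtOH, cat. AcOH) should give the tosylhydrazone F8. Reduction with catecholborane (CHCl3, 0 °C) followed by NaOAc·3H2O at 50 °C should give the methylene compound 23 by loss of sulfinate and N2 from the intermediate diazene.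

**Further compounds**

F1 | step 11 | (5S)-5-methyl-5-[(2E)-2-methyloctadec-2-en-1-yl]furan-2(5H)-one | C[C@@]1(C/C(C)=C/CCCCCCCCCCCCCCC)OC(=O)C=C1
F2 | step 11 | (5S)-5-methyl-5-{[(2R,3R)-2-methyl-3-pentadecyloxiran-2-yl]methyl}furan-2(5H)-one | C[C@@]1(C[C@@]2(C)O[C@@H]2CCCCCCCCCCCCCCC)OC(=O)C=C1
F3 | step 11 | (5S)-5-[(2S,3R)-2-hydroperoxy-3-hydroxy-2-methyloctadecyl]-5-methylfuran-2(5H)-one | C[C@@]1(C[C@](C)(OO)[C@H](O)CCCCCCCCCCCCCCC)OC(=O)C=C1
F4 | step 10 | triethyl{[(3S,5E)-3,5-dimethylhenicosa-1,5-dien-3-yl]oxy}silane | C=C[C@@](C)(O[Si](CC)(CC)CC)C/C(C)=C/CCCCCCCCCCCCCCC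
F5 | step 10 | triethylsilyl ether of epoxide 14 | C=C[C@@](C)(O[Si](CC)(CC)CC)C[C@@]1(C)O[C@@H]1CCCCCCCCCCCCCCC
F6 | step 10 | C4 O-triethylsilyl ether of hydroperoxy alcohol 16 | C=C[C@@](C)(O[Si](CC)(CC)CC)C[C@](C)(OO)[C@H](O)CCCCCCCCCCCCCCC
F7 | step 12 | (3S,4aS,7aS)-3-hexadecanoyl-3,4a-dimethyl-tetrahydrofuro[3,2-c][1,2]dioxin-6-one | CCCCCCCCCCCCCCCC(=O)[C@]1(C)C[C@]2(C)OC(=O)C[C@@H]2OO1
F8 | step 12 | p-toluenesulfonylhydrazone of ketone F7 | CCCCCCCCCCCCCCCC(=NNS(=O)(=O)c1ccc(C)cc1)[C@]1(C)C[C@]2(C)OC(=O)C[C@@H]2OO1
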